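The 2-pyranone ring is cut at C4'–C5' and O1'–C2'. Its C2'–C3'–C4' atoms are a malonyl unit whose C3' already carries the methylene bridge to C5 of the dihydrobenzofuran, and C5', C6' and O1' are the enol of symmetric 3-pentanone. In one operation the key step C-acylates the ketone's silyl enol ether and lactonises through the enol oxygen, growing the whole 6-ethyl-4-hydroxy-5-methylpyranone on the finished, stereodefined core. The precursor is the 4,6-di-O-acetyl arylmethylmalonyl dichloride. It is assembled by a Trost cyclisation (C2) and a phenol conjugate addition to di-tert-butyl methylenemalonate, and its acid chlorides are unmasked without protic acid.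

Key step: step 16

Assumption: the (S,S)-Trost ligand is taken to give the (2S)-dihydrobenzofuran from the (E)-carbonate, by analogy with closely related (E)-4-aryl-2-methylbut-2-enyl carbonates; if the sense is opposite on this substrate, the (R,R)-ligand is used.

Remark: CIP analysis of the target SMILES gives S at C2 of the dihydrobenzofuran and S in the 2-methylbutanoyl chain; the route is planned for this isomer.

Step 1
Reactants: 1 (S)-2-methylbutanoic acid; 2 phloroglucinol
Product: 4 (S)-2-methyl-1-(2,4,6-trihydroxyphenyl)butan-1-one, via (S)-2-methylbutanoyl chloride 3 (not isolated)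
Conditions: (COCl)2, cat. DMF, CH2Cl2, 0 °C→rt; then 2, AlCl3, PhNO2/CH2Cl2, 0 °C→rt; aq. HCl
Reagents that add atoms: none
Why: Neutral acid chloride formation followed by Friedel–Crafts C-acylation of the symmetrical triol should stop at the mono-ketone because the product is deactivated as its aluminium chelate; the (S)-centre comes from the chiral pool and no base is present to enolise it.

Step 2
Reactants: 4 (S)-2-methyl-1-(2,4,6-trihydroxyphenyl)butan-1-one
Product: 5 (S)-1-[2,6-dihydroxy-4-(triisopropylsilyloxy)phenyl]-2-methylbutan-1-one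
Conditions: TIPSCl (1.05 equiv), imidazole, DMF, 0 °C
Reagents that add atoms: chlorotriisopropylsilane, CC(C)[Si](Cl)(C(C)C)C(C)C
Why: Regioselective O-silylation: the non-chelated 4-OH is the most acidic and least hindered hydroxyl, so the bulky silyl chloride should react there and leave the two ketone-chelated phenols free.

Step 3
Reactants: 5 (S)-1-[2,6-dihydroxy-4-(triisopropylsilyloxy)phenyl]-2-methylbutan-1-one
Product: 6 (S)-1-[2-(allyloxy)-6-hydroxy-4-(triisopropylsilyloxy)phenyl]-2-methylbutan-1-one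
Conditions: allyl bromide (1.1 equiv), K2CO3, acetone, 50 °C
Reagents that add atoms: allyl bromide, C=CCBr
Why: Williamson O-allylation of one of two equivalent chelated phenols; once one is etherified the other is more strongly hydrogen-bonded and less acidic, which should hold the reaction at the mono-ether.

Step 4
Reactants: 6 (S)-1-[2-(allyloxy)-6-hydroxy-4-(triisopropylsilyloxy)phenyl]-2-methylbutan-1-one
Product: 7 (S)-1-[3-allyl-2,6-dihydroxy-4-(triisopropylsilyloxy)phenyl]-2-methylbutan-1-one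
Conditions: 1,2-dichlorobenzene, 185 °C, sealed tube
Reagents that add atoms: none
Why: Aromatic Claisen rearrangement ([3,3]-sigmatropic shift, then enolisation) should deliver the allyl group to C3, the only unsubstituted ortho position of the ether oxygen, in a neutral medium that does not enolise the ketone.

Step 5
Reactants: 7 (S)-1-[3-allyl-2,6-dihydroxy-4-(triisopropylsilyloxy)phenyl]-2-methylbutan-1-one
Product: 8 (S)-1-{2,6-dihydroxy-3-[(E)-3-methyl-4-oxobut-2-en-1-yl]-4-(triisopropylsilyloxy)phenyl}-2-methylbutan-1-one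
Conditions: methacrolein (excess), Hoveyda–Grubbs II (5 mol%), CH2Cl2, 40 °C
Reagents that add atoms: methacrolein, C=C(C)C=O
Why: Olefin cross-metathesis of a terminal alkene with excess methacrolein should give the trisubstituted enal as the (E)-isomer, with the phenols and the hindered ketone as spectators.

Step 6
Reactants: 8 (S)-1-{2,6-dihydroxy-3-[(E)-3-methyl-4-oxobut-2-en-1-yl]-4-(triisopropylsilyloxy)phenyl}-2-methylbutan-1-one
Product: 9 (S)-1-{2,6-dihydroxy-3-[(E)-4-hydroxy-3-methylbut-2-en-1-yl]-4-(triisopropylsilyloxy)phenyl}-2-methylbutan-1-one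
Conditions: NaBH4, CeCl3·7H2O, MeOH, −40 °C
Reagents that add atoms: none
Why: Luche 1,2-reduction of the enal; the doubly ortho-substituted, chelated aryl ketone should not be reduced at this temperature.

Step 7
Reactants: 9 (S)-1-{2,6-dihydroxy-3-[(E)-4-hydroxy-3-methylbut-2-en-1-yl]-4-(triisopropylsilyloxy)phenyl}-2-methylbutan-1-one
Product: 10 (S)-1-{2,6-dihydroxy-3-[(E)-4-(methoxycarbonyloxy)-3-methylbut-2-en-1-yl]-4-(triisopropylsilyloxy)phenyl}-2-methylbutan-1-one
Conditions: ClCO2Me (1.1 equiv), pyridine, CH2Cl2, −10 °C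
Reagents that add atoms: methyl chloroformate, COC(=O)Cl
Why: Chemoselective O-acylation (carbonate formation): the primary allylic alcohol should react with the chloroformate far faster than the two hindered, chelated phenols.

Step 8
Reactants: 10 (S)-1-{2,6-dihydroxy-3-[(E)-4-(methoxycarbonyloxy)-3-methylbut-2-en-1-yl]-4-(triisopropylsilyloxy)phenyl}-2-methylbutan-1-one
Product: 11 (S)-1-[(2S)-6-hydroxy-2-(prop-1-en-2-yl)-4-(triisopropylsilyloxy)-2,3-dihydrobenzofuran-7-yl]-2-methylbutan-1-one
Conditions: Pd2(dba)3·CHCl3 (2.5 mol%), (S,S)-Trost ligand (7.5 mol%), AcOH (1 equiv), CH2Cl2 (0.03 M), rt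
Reagents that add atoms: none
Why: Trost asymmetric allylic alkylation: ionisation of the carbonate gives a π-allyl palladium complex, the only phenol that can reach it (the one next to the chain and ortho to the ketone, since O4 is silylated) closes 5-exo at the internal terminus, and the chiral ligand pocket sets C2 as S.

Step 9
Reactants: 11 (S)-1-[(2S)-6-hydroxy-2-(prop-1-en-2-yl)-4-(triisopropylsilyloxy)-2,3-dihydrobenzofuran-7-yl]-2-methylbutan-1-one
Product: 12 (S)-1-[(2S)-4,6-dihydroxy-2-(prop-1-en-2-yl)-2,3-dihydrobenzofuran-7-yl]-2-methylbutan-1-one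
Conditions: TBAF, AcOH, THF, 0 °C
Reagents that add atoms: none
Why: Fluoride cleavage of the aryl silyl ether under acetic acid buffering; nothing else in the molecule is fluoride-labile.

Step 10
Reactants: 13 di-tert-butyl malonate
Product: 14 di-tert-butyl methylenemalonate
Conditions: (CH2O)n, cat. KOAc, cat. Cu(OAc)2·H2O, AcOH, 95 °C; distillation
Reagents that add atoms: formaldehyde (as paraformaldehyde), C=O
Why: Knoevenagel condensation of the malonate with formaldehyde followed by distillation; the bulky esters make this methylenemalonate isolable and storable.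

Step 11
Reactants: 12 (S)-1-[(2S)-4,6-dihydroxy-2-(prop-1-en-2-yl)-2,3-dihydrobenzofuran-7-yl]-2-methylbutan-1-one; 14 di-tert-butyl methylenemalonate
Product: 15 di-tert-butyl 2-{[(2S)-4,6-dihydroxy-7-[(S)-2-methylbutanoyl]-2-(prop-1-en-2-yl)-2,3-dihydrobenzofuran-5-yl]methyl}malonate
Conditions: iPr2NEt (0.3 equiv), MeCN, 0 °C→rt, slow addition of 14 (1.05 equiv)
Reagents that add atoms: none
Why: Michael (Friedel–Crafts-type) C-alkylation of an acylphloroglucinol by a methylene-1,3-dicarbonyl acceptor: the phenoxide of 12 should attack through C5, its only free ring carbon, flanked by two oxygens, while oxa-Michael adducts revert and the tert-butyl esters resist lactonisation by the neighbouring phenols.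

Step 12
Reactants: 15 di-tert-butyl 2-{[(2S)-4,6-dihydroxy-7-[(S)-2-methylbutanoyl]-2-(prop-1-en-2-yl)-2,3-dihydrobenzofuran-5-yl]methyl}malonate
Product: 16 di-tert-butyl 2-{[(2S)-4,6-diacetoxy-7-[(S)-2-methylbutanoyl]-2-(prop-1-en-2-yl)-2,3-dihydrobenzofuran-5-yl]methyl}malonate
Conditions: Ac2O, pyridine, cat. DMAP, CH2Cl2, 0 °C→rt
Reagents that add atoms: acetic anhydride, CC(=O)OC(C)=O
Why: DMAP-catalysed O-acetylation of both phenols, which makes the phenolic oxygens non-nucleophilic for the acid chloride chemistry ahead; the acetates are installed only now, when no formyl or free carboxyl group is nearby.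

Step 13
Reactants: 16 di-tert-butyl 2-{[(2S)-4,6-diacetoxy-7-[(S)-2-methylbutanoyl]-2-(prop-1-en-2-yl)-2,3-dihydrobenzofuran-5-yl]methyl}malonate
Product: 18 2-{[(2S)-4,6-diacetoxy-7-[(S)-2-methylbutanoyl]-2-(prop-1-en-2-yl)-2,3-dihydrobenzofuran-5-yl]methyl}malonic acid, via bis(trimethylsilyl) malonate 17 (not isolated)
Conditions: TMSOTf (2.5 equiv), 2,6-lutidine, CH2Cl2, 0 °C; then aq. NaH2PO4 (pH 3), 0 °C; used at once
Reagents that add atoms: none
Why: Silyl triflate-mediated cleavage of tert-butyl esters (loss of isobutene to the hindered base) gives silyl esters that hydrolyse on work-up, so no protic acid meets the isopropenyl group, the aryl acetates stay, and the hindered ketone, which would give a tetrasubstituted enol ether, should not be silylated at 0 °C.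

Step 14
Reactants: 18 2-{[(2S)-4,6-diacetoxy-7-[(S)-2-methylbutanoyl]-2-(prop-1-en-2-yl)-2,3-dihydrobenzofuran-5-yl]methyl}malonic acid
Product: 19 2-{[(2S)-4,6-diacetoxy-7-[(S)-2-methylbutanoyl]-2-(prop-1-en-2-yl)-2,3-dihydrobenzofuran-5-yl]methyl}malonyl dichloride
Conditions: 1-chloro-N,N,2-trimethylprop-1-en-1-amine (Ghosez's reagent, 2.2 equiv), CH2Cl2, 0 °C→rt; used crude
Reagents that add atoms: 1-chloro-N,N,2-trimethylprop-1-en-1-amine, CC(C)=C(Cl)N(C)C
Why: Acid chloride formation with an α-chloroenamine under neutral conditions, in which the proton ends on the amide by-product, so no HCl is released near the alkene.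

Step 15
Reactants: 20 3-pentanone
Product: 21 (Z)-trimethyl(pent-2-en-3-yloxy)silane
Conditions: TMSOTf, Et3N, Et2O, 0 °C; distillation
Reagents that add atoms: trimethylsilyl triflate, C[Si](C)(C)OS(=O)(=O)C(F)(F)F
Why: Soft enolisation and O-silylation of the symmetrical ketone should give mainly the (Z)-enol ether; either geometry would serve, since it is lost in the pyranone.

Step 16
Reactants: 19 2-{[(2S)-4,6-diacetoxy-7-[(S)-2-methylbutanoyl]-2-(prop-1-en-2-yl)-2,3-dihydrobenzofuran-5-yl]methyl}malonyl dichloride; 21 (Z)-trimethyl(pent-2-en-3-yloxy)silane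
Product: 23 (2S)-5-[(6-ethyl-4-hydroxy-5-methyl-2-oxo-2H-pyran-3-yl)methyl]-7-[(S)-2-methylbutanoyl]-2-(prop-1-en-2-yl)-2,3-dihydrobenzofuran-4,6-diyl diacetate, via 3,5-dioxoheptanoyl chloride 22 (not isolated)
Conditions: 21 (2.5 equiv), 2,6-di-tert-butyl-4-methylpyridine (1.2 equiv), CH2Cl2, −78 °C→rt
Reagents that add atoms: none
Why: The nucleophilic carbon of the silyl enol ether attacks one acyl chloride of 19 (or the (chlorocarbonyl)ketene formed from it by loss of HCl to the hindered base), and loss of Me3SiCl gives the 3,5-dioxo acid chloride 22 with the new C4'–C5' bond. The enol oxygen of the 5-keto group then attacks the remaining acyl chloride in a 6-exo-trig addition–elimination that forms O1'–C2' and closes the ring, which tautomerises to the 4-hydroxy-2-pyranone. The closest known reaction is the condensation of malonyl dichlorides, including monosubstituted ones, and of (chlorocarbonyl)ketenes with ketone silyl enol ethers to give 4-hydroxy-2-pyranones. No stereocentre is created, and C2 and the side-chain centre are remote and untouched. The step needs C-acylation before O-acylation, ring closure before a second intermolecular acylation, and no free HCl; the soft silyl enol ether, its excess and the hindered pyridine should provide this, while the two acetates keep the flanking phenolic oxygens from lactonising onto the acid chloride. 3-Pentanone is symmetric, so the 5-methyl-6-ethyl pattern follows without a regiochemical choice.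

Step 17
Reactants: 23 (2S)-5-[(6-ethyl-4-hydroxy-5-methyl-2-oxo-2H-pyran-3-yl)methyl]-7-[(S)-2-methylbutanoyl]-2-(prop-1-en-2-yl)-2,3-dihydrobenzofuran-4,6-diyl diacetate
Product: 24 6-ethyl-4-hydroxy-3-{[(2S)-4,6-dihydroxy-7-[(S)-2-methylbutanoyl]-2-(prop-1-en-2-yl)-2,3-dihydrobenzofuran-5-yl]methyl}-5-methyl-2H-pyran-2-one (CNP0261501.1)
Conditions: K2CO3 (3 equiv), MeOH, 0 °C, Ar; then dil. HCl to pH 4, 0 °C
Reagents that add atoms: none
Why: Base-mediated transesterification (methanolysis) of the two aryl acetates, which are activated esters of acidic phenols; the pyranone is shielded as its 4-oxido anion and the phenoxides formed keep the ketone from enolising.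

Compound list
1 | (S)-2-methylbutanoic acid | CC[C@H](C)C(=O)O | starting material
2 | phloroglucinol | Oc1cc(O)cc(O)c1 | starting material
3 | (S)-2-methylbutanoyl chloride | CC[C@H](C)C(=O)Cl | intermediate
4 | (S)-2-methyl-1-(2,4,6-trihydroxyphenyl)butan-1-one | CC[C@H](C)C(=O)c1c(O)cc(O)cc1O | intermediate
5 | (S)-1-[2,6-dihydroxy-4-(triisopropylsilyloxy)phenyl]-2-methylbutan-1-one | CC[C@H](C)C(=O)c1c(O)cc(O[Si](C(C)C)(C(C)C)C(C)C)cc1O | intermediate
6 | (S)-1-[2-(allyloxy)-6-hydroxy-4-(triisopropylsilyloxy)phenyl]-2-methylbutan-1-one | CC[C@H](C)C(=O)c1c(O)cc(O[Si](C(C)C)(C(C)C)C(C)C)cc1OCC=C | intermediate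
7 | (S)-1-[3-allyl-2,6-dihydroxy-4-(triisopropylsilyloxy)phenyl]-2-methylbutan-1-one | CC[C@H](C)C(=O)c1c(O)cc(O[Si](C(C)C)(C(C)C)C(C)C)c(CC=C)c1O | intermediate
8 | (S)-1-{2,6-dihydroxy-3-[(E)-3-methyl-4-oxobut-2-en-1-yl]-4-(triisopropylsilyloxy)phenyl}-2-methylbutan-1-one | CC[C@H](C)C(=O)c1c(O)cc(O[Si](C(C)C)(C(C)C)C(C)C)c(C/C=C(\C)C=O)c1O | intermediate
9 | (S)-1-{2,6-dihydroxy-3-[(E)-4-hydroxy-3-methylbut-2-en-1-yl]-4-(triisopropylsilyloxy)phenyl}-2-methylbutan-1-one | CC[C@H](C)C(=O)c1c(O)cc(O[Si](C(C)C)(C(C)C)C(C)C)c(C/C=C(\C)CO)c1O | intermediate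
10 | (S)-1-{2,6-dihydroxy-3-[(E)-4-(methoxycarbonyloxy)-3-methylbut-2-en-1-yl]-4-(triisopropylsilyloxy)phenyl}-2-methylbutan-1-one | CC[C@H](C)C(=O)c1c(O)cc(O[Si](C(C)C)(C(C)C)C(C)C)c(C/C=C(\C)COC(=O)OC)c1O | intermediate
11 | (S)-1-[(2S)-6-hydroxy-2-(prop-1-en-2-yl)-4-(triisopropylsilyloxy)-2,3-dihydrobenzofuran-7-yl]-2-methylbutan-1-one | C=C(C)[C@@H]1Cc2c(O[Si](C(C)C)(C(C)C)C(C)C)cc(O)c(C(=O)[C@@H](C)CC)c2O1 | intermediate
12 | (S)-1-[(2S)-4,6-dihydroxy-2-(prop-1-en-2-yl)-2,3-dihydrobenzofuran-7-yl]-2-methylbutan-1-one | C=C(C)[C@@H]1Cc2c(O)cc(O)c(C(=O)[C@@H](C)CC)c2O1 | intermediate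
13 | di-tert-butyl malonate | CC(C)(C)OC(=O)CC(=O)OC(C)(C)C | starting material
14 | di-tert-butyl methylenemalonate | C=C(C(=O)OC(C)(C)C)C(=O)OC(C)(C)C | intermediate
15 | di-tert-butyl 2-{[(2S)-4,6-dihydroxy-7-[(S)-2-methylbutanoyl]-2-(prop-1-en-2-yl)-2,3-dihydrobenzofuran-5-yl]methyl}malonate | C=C(C)[C@@H]1Cc2c(O)c(CC(C(=O)OC(C)(C)C)C(=O)OC(C)(C)C)c(O)c(C(=O)[C@@H](C)CC)c2O1 | intermediate
16 | di-tert-butyl 2-{[(2S)-4,6-diacetoxy-7-[(S)-2-methylbutanoyl]-2-(prop-1-en-2-yl)-2,3-dihydrobenzofuran-5-yl]methyl}malonate | C=C(C)[C@@H]1Cc2c(OC(C)=O)c(CC(C(=O)OC(C)(C)C)C(=O)OC(C)(C)C)c(OC(C)=O)c(C(=O)[C@@H](C)CC)c2O1 | intermediate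
17 | bis(trimethylsilyl) 2-{[(2S)-4,6-diacetoxy-7-[(S)-2-methylbutanoyl]-2-(prop-1-en-2-yl)-2,3-dihydrobenzofuran-5-yl]methyl}malonate | C=C(C)[C@@H]1Cc2c(OC(C)=O)c(CC(C(=O)O[Si](C)(C)C)C(=O)O[Si](C)(C)C)c(OC(C)=O)c(C(=O)[C@@H](C)CC)c2O1 | intermediate
18 | 2-{[(2S)-4,6-diacetoxy-7-[(S)-2-methylbutanoyl]-2-(prop-1-en-2-yl)-2,3-dihydrobenzofuran-5-yl]methyl}malonic acid | C=C(C)[C@@H]1Cc2c(OC(C)=O)c(CC(C(=O)O)C(=O)O)c(OC(C)=O)c(C(=O)[C@@H](C)CC)c2O1 | intermediate
19 | 2-{[(2S)-4,6-diacetoxy-7-[(S)-2-methylbutanoyl]-2-(prop-1-en-2-yl)-2,3-dihydrobenzofuran-5-yl]methyl}malonyl dichloride | C=C(C)[C@@H]1Cc2c(OC(C)=O)c(CC(C(=O)Cl)C(=O)Cl)c(OC(C)=O)c(C(=O)[C@@H](C)CC)c2O1 | intermediate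
20 | 3-pentanone | CCC(=O)CC | starting material
21 | (Z)-trimethyl(pent-2-en-3-yloxy)silane | C/C=C(\O[Si](C)(C)C)CC | intermediate
22 | 2-{[(2S)-4,6-diacetoxy-7-[(S)-2-methylbutanoyl]-2-(prop-1-en-2-yl)-2,3-dihydrobenzofuran-5-yl]methyl}-4-methyl-3,5-dioxoheptanoyl chloride (mixture of epimers and enol forms at the two chain centres) | C=C(C)[C@@H]1Cc2c(OC(C)=O)c(CC(C(=O)Cl)C(=O)C(C)C(=O)CC)c(OC(C)=O)c(C(=O)[C@@H](C)CC)c2O1 | intermediate
23 | (2S)-5-[(6-ethyl-4-hydroxy-5-methyl-2-oxo-2H-pyran-3-yl)methyl]-7-[(S)-2-methylbutanoyl]-2-(prop-1-en-2-yl)-2,3-dihydrobenzofuran-4,6-diyl diacetate | C=C(C)[C@@H]1Cc2c(OC(C)=O)c(Cc3c(O)c(C)c(CC)oc3=O)c(OC(C)=O)c(C(=O)[C@@H](C)CC)c2O1 | intermediate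
24 | 6-ethyl-4-hydroxy-3-{[(2S)-4,6-dihydroxy-7-[(S)-2-methylbutanoyl]-2-(prop-1-en-2-yl)-2,3-dihydrobenzofuran-5-yl]methyl}-5-methyl-2H-pyran-2-one | C=C(C)[C@@H]1Cc2c(O)c(Cc3c(O)c(C)c(CC)oc3=O)c(O)c(C(=O)[C@@H](C)CC)c2O1 | target

Total step count: 17. Longest linear sequence: 15 (steps 1–9, 11–14, 16, 17); steps 10 and 15 are one-step side branches.

Steps most likely to fail

Step 16. The bimolecular C-acylation may be outrun by self-condensation of the malonyl dichloride or its ketene, or by O-acylation of the acidic pyranone product, and liberated acid may add to the isopropenyl group. Fallback: the pyranone is made first and the methylene bridge is formed afterwards. Enol ether 21 is condensed with malonyl dichloride itself (Et2O, −78 °C→rt) to give 6-ethyl-4-hydroxy-5-methyl-2H-pyran-2-one F1. Treatment of F1 with Eschenmoser's salt (MeCN, rt) gives the Mannich base 3-[(dimethylamino)methyl]-6-ethyl-4-hydroxy-5-methyl-2H-pyran-2-one F2. Warming F2 with diol 12 (dioxane, 60–80 °C) expels dimethylamine, and the 3-methylenepyran-2,4-dione so formed should be captured by C5 of 12. This fallback sets out from 12 and 21 and returns to the route at target 24.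

Step 11. C-alkylation may be slow compared with base-initiated oligomerisation of the acceptor, or the reaction may stall at reversible O-adducts. Fallback: the roles of electrophile and nucleophile are exchanged. Diol 12 is aminomethylated at C5 with Eschenmoser's salt (CH2Cl2, rt) to give (S)-1-[(2S)-5-[(dimethylamino)methyl]-4,6-dihydroxy-2-(prop-1-en-2-yl)-2,3-dihydrobenzofuran-7-yl]-2-methylbutan-1-one F3. Heating F3 with the sodium salt of di-tert-butyl malonate 13 (NaH, dioxane, 80 °C) should generate the ortho-quinone methide, which the malonate traps. This fallback sets out from 12 and returns at 15.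

Step 8. Facial discrimination in the ring closure may be insufficient, or re-ionisation of the allylic aryl ether by palladium may erode it. Fallback: C2 is set by reagent-controlled epoxidation. Allylic alcohol 9 undergoes Sharpless epoxidation (Ti(OiPr)4 in excess over the phenols, D-(−)-diisopropyl tartrate, t-BuOOH, 4 Å MS, CH2Cl2, −20 °C) to give (S)-1-[2,6-dihydroxy-3-{[(2R,3R)-3-(hydroxymethyl)-3-methyloxiran-2-yl]methyl}-4-(triisopropylsilyloxy)phenyl]-2-methylbutan-1-one F4. The neighbouring phenol opens the epoxide at its CH carbon with inversion (5-exo, titanium-mediated, completed with DBU if needed) to give (S)-1-[(2S)-2-[(2R)-1,2-dihydroxypropan-2-yl]-6-hydroxy-4-(triisopropylsilyloxy)-2,3-dihydrobenzofuran-7-yl]-2-methylbutan-1-one F5. Thiocarbonyldiimidazole (THF, rt) converts the diol into (S)-1-[(2S)-6-hydroxy-2-[(4R)-4-methyl-2-thioxo-1,3-dioxolan-4-yl]-4-(triisopropylsilyloxy)-2,3-dihydrobenzofuran-7-yl]-2-methylbutan-1-one F6. Corey–Winter fragmentation of F6 (1,3-dimethyl-2-phenyl-1,3,2-diazaphospholidine, 40 °C) should give the isopropenyl group with no regiochemical ambiguity. This fallback sets out from 9 and returns at 11.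

Further compounds
F1 | step 16 | 6-ethyl-4-hydroxy-5-methyl-2H-pyran-2-one | CCc1oc(=O)cc(O)c1C
F2 | step 16 | 3-[(dimethylamino)methyl]-6-ethyl-4-hydroxy-5-methyl-2H-pyran-2-one | CCc1oc(=O)c(CN(C)C)c(O)c1C
F3 | step 11 | (S)-1-[(2S)-5-[(dimethylamino)methyl]-4,6-dihydroxy-2-(prop-1-en-2-yl)-2,3-dihydrobenzofuran-7-yl]-2-methylbutan-1-one | C=C(C)[C@@H]1Cc2c(O)c(CN(C)C)c(O)c(C(=O)[C@@H](C)CC)c2O1
F4 | step 8 | (S)-1-[2,6-dihydroxy-3-{[(2R,3R)-3-(hydroxymethyl)-3-methyloxiran-2-yl]methyl}-4-(triisopropylsilyloxy)phenyl]-2-methylbutan-1-one | CC[C@H](C)C(=O)c1c(O)cc(O[Si](C(C)C)(C(C)C)C(C)C)c(C[C@H]2O[C@]2(C)CO)c1O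
F5 | step 8 | (S)-1-[(2S)-2-[(2R)-1,2-dihydroxypropan-2-yl]-6-hydroxy-4-(triisopropylsilyloxy)-2,3-dihydrobenzofuran-7-yl]-2-methylbutan-1-one | OC[C@@](C)(O)[C@@H]1Cc2c(O[Si](C(C)C)(C(C)C)C(C)C)cc(O)c(C(=O)[C@@H](C)CC)c2O1
F6 | step 8 | (S)-1-[(2S)-6-hydroxy-2-[(4R)-4-methyl-2-thioxo-1,3-dioxolan-4-yl]-4-(triisopropylsilyloxy)-2,3-dihydrobenzofuran-7-yl]-2-methylbutan-1-one | C[C@@]1(COC(=S)O1)[C@@H]2Cc3c(O[Si](C(C)C)(C(C)C)C(C)C)cc(O)c(C(=O)[C@@H](C)CC)c3O2
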